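Numbering used throughout: carbocycles carry the numbering of the target (C1 = quaternary carbinol carbon bearing the exocyclic carbon C7, C2 = its allylic neighbour, C3=C4, C5, C6). Sugars carry carbohydrate numbering, and the one-carbon branch on sugar C2 is called C7 from the start. Sugar C1, C2, C3, C4, C5, C6 become ring carbons C2, C1, C6, C5, C4, C3. Compound numbers 1–22 are those of the steps below.

## Analysis of the target

Target 22 is a cyclohex-3-ene that carries five oxygen functions, namely a tertiary carbinol at C1 that also bears the benzoyloxymethyl arm C7, benzoates on the two allylic carbons C2 and C5, and a free secondary hydroxyl at C6. The four stereocentres C5, C6, C1 and C2 are contiguous, with O1, O2 and O6 on one face of the ring and O5 and C7 on the other, so that the C1/C6 diol is cis, the C1 hydroxyl and the C2 benzoate are cis, and the C5 and C6 oxygens are trans. The sensitive groups are the three benzoates, which can migrate to a neighbouring free hydroxyl or be cleaved by base, the two allylic esters, which can ionise or suffer SN2' attack, and, in any carbonyl-containing precursor, the β-oxygen substituents that invite elimination. The synthesis is hard because the fully substituted C1 must be set relative to three neighbours and because five oxygens must be told apart, three of them acylated and two free, one of the free ones tertiary. The strategy rests on the observation that the ring carbons C2, C1, C6, C5, C4 and C3 are C1 to C6 of D-mannose 1. Mannose C2, C3 and C4 already have the configurations needed at C1, C6 and C5, C7 can come from formaldehyde 3 in place of H-2, and the cis O1/O6 pair, the two hydroxyls that stay free, is the mannose 2,3-cis-diol, which a single acetonide can mask from the first step to the last. Only C2 has to be created, and C4 has to be turned from a carbonyl carbon into an alkene carbon.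

## Retrosynthetic reasoning

22 from 21. The first cut removes no skeletal bond: the free O1/O6 hydroxyls are traced back to the C1/C6 acetonide of 21. With acetal cleavage last, the only hydroxyls ever exposed beside the three benzoates are the two that must stay free. The forward step has to open a cis-fused dioxolane under acid without acyl migration.

21 from 19 and 20. The C2–O bond of the third benzoate is cut at the allylic carbon, giving allylic alcohol 19 and benzoic acid 20. It is cut with inversion because the ring-forming aldol is expected to place the C2 hydroxyl trans to O1, whereas 22 needs it cis. An SN2 esterification at the allylic carbinol corrects this in the same step that introduces the ester. The forward reaction must be a clean SN2, not SN2', next to the quaternary C1.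

19 from 12, through 18, 17, 16, 15, 14 and 13. The C3=C4 alkene is traced back to the C4 ketone of ketol 12: syn elimination of selenoxide 17, made from selenide 16, which comes from alcohol 14 through triflate 15, and 14 from ketone 13 by hydride reduction. A selenoxide is chosen because it eliminates away from the oxygen-bearing C5, so the double bond forms toward C3 whatever the configuration at C4. The C2 hydroxyl is carried as a silyl ether from 13 to 18 so that it stays distinct from the C4 hydroxyl and cannot be lost by β-elimination; it is released in 19 only when it is needed.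

12 from 10, through 11. The C2–C3 ring bond of 12 is cut by a retro-aldol to the mercurated keto-aldehyde 11, which is the ring-opened form of the hex-5-enopyranose 10. This cut turns the carbocycle into a pyranose in which C1, C5 and C6 are already correct. The quaternary C1 makes the aldehyde non-enolisable, so only one aldol is possible. The forward reaction has to close a six-membered ring and set C2.

10 from 7, through 9 and 8. The exocyclic enol ether of 10 is traced back to primary iodide 9 by dehydrohalogenation, the O4 ester of 9 to alcohol 8 and benzoyl chloride 5, and the iodide of 8 to diol 7. These changes come after the branch is in place because they need O6 and O4 to be the only free hydroxyls.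

7 from 4 and 5, through 6. Diol 7 comes from bis-acetonide 6 by cleavage of the 4,6-acetal alone, and 6 from lactol 4 by acylation of its two hydroxyls with 5. The anomeric oxygen is acylated rather than methylated for four reasons: the ester goes on together with the C7 benzoate; no acidic glycosidation is needed that would strip the 2,3-acetonide; the pyranose is locked before O4 is freed; and the acyloxy group departs in the ring-forming step just as an alkoxy group would.

4 from 2 and 3. The bond between sugar C2 and C7 is cut by a retro-aldol to lactol 2 and formaldehyde 3. This uses the only enolisable position of the aldose, and the cis-fused dioxolane dictates the configuration of the new quaternary centre.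

2 from 1. Both acetals are removed to reach D-mannose 1. Fixing the sugar as a pyranose with the 2,3-acetonide already in place at this first stage means that this acetal never has to be put back on a polyol in which the new C7 hydroxyl could compete for O2.

## Alternatives that were turned down

Alternative 1: The C1–C6 bond is cut, which leads to the open-chain (Z)-keto-aldehyde A2 with a C1 ketone, a C6 aldehyde and p-methoxybenzyl ethers at O2, O5 and O7. In the forward sense samarium diiodide A3, SmI2, a reagent of divalent samarium, would reduce both carbonyls of A2 to ketyls and couple them to the cyclohexene cis-diol A1.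
- For: the cis C1/C6 diol, quaternary carbinol included, is made in the ring-closing step through a samarium-bridged diolate, and the C3=C4 alkene is already present. No carbonyl has to be removed afterwards, so on redox economy after cyclisation this plan is stronger than the chosen route, which spends steps 9–13 on turning a ketone into the alkene.
- Against: A2 combines an α,α'-dialkoxy ketone (reductive C–O cleavage by A3 competes with ketyl coupling), an epimerisable α-alkoxy aldehyde and a cis-alkene between two allylic ethers, and it must be built acyclically with two stereocentres and defined alkene geometry.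
- Against: the new diol normally forms anti to both flanking alkoxy groups, but 22 needs it anti to O5 and syn to O2, so one control element is mismatched.
- Against: A1 still needs diol protection and exchange of three ethers for benzoates.
- Comparison: the chosen route takes C1, C5 and C6 from 1, leaves only C2 open and can correct C2 by inversion.

Alternative 2: The C2–O bond is cut in the achiral para-quinol A5. In the forward sense a chiral BINOL-derived phosphoric acid would let the tertiary hydroxyl of A5 form a hemiacetal with acetaldehyde A6 and add that oxygen to one of the two enantiotopic enone carbons, giving the cis-fused ethylidene acetal A4.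
- For: A5 is achiral and small, and the key step is catalytic, enantioselective and sets C1 and the C2 oxygen cis in one operation. Up to this point the plan is clearly shorter than the chosen route, which needs seven steps before its key step, and it uses no chiral-pool material.
- Against: A4 holds only two of the four ring stereocentres. Its remaining enone must be converted into the trans C5/C6 oxygens (O6 cis to O1), and the C4 carbonyl must then be removed with formation of C3=C4. That costs more stereocontrolled redox steps than were saved, each relying on induction from the bicyclic acetal.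
- Against: the β-alkoxy ketone of A4 can revert by retro-oxa-Michael addition and lose enantiopurity, and the acetal oxygen at C2 must later be told apart from O1.
- Comparison: the chosen route offers three secure stereocentres and a protecting-group pattern that already matches 22.

Alternative 3: The C1–C2 bond is cut, leading to the saturated keto-aldehyde A8 with a C1 ketone bearing the protected C7, a C2 aldehyde and the C5/C6 diol as an acetonide. In the forward sense a chiral triazolium-derived carbene would turn the aldehyde of A8 into an acyl anion equivalent that adds to the ketone, giving acyloin A7 with the quaternary carbinol.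
- For: the C2 carbonyl of A7 is well placed; dehydrogenation to the C3=C4 enone and 1,2-reduction would give the C2 allylic alcohol directly. On carbonyl placement this plan is better than the chosen route, whose C4 ketone must be reduced and eliminated.
- Against: O5 and O6 of 22 are trans, so the acetonide of A7 is trans-fused to the new ring and the cyclisation must build a strained bicycle.
- Against: the catalyst must deliver the C1 hydroxyl cis to O6 at a ketone flanked by two α-oxygen substituents, with an uncertain match to the bias of the dioxolane.
- Against: the acetonide of A7 spans O5, which is to be acylated, and O6, which is to stay free, and so gives no differentiation; together with the ether on C7 this adds protecting-group steps.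
- Comparison: in the chosen route the acetonide spans exactly the two hydroxyls that remain free, and C1 comes from the sugar.

Key step: step 8

Remarks on the chemistry (assumptions):
- Glycosyl benzoates 6–10 are drawn as α-anomers; the anomeric carbon becomes the aldehyde carbon in step 8, so any β-anomer converges on 12.
- The C4 configuration drawn for 14–17 is the predicted one; C4 becomes sp2 in step 12, so its epimer would converge on 18.

## Route

Step 1
Reactants: 1 D-mannose
Product: 2 2,3:4,6-di-O-isopropylidene-α-D-mannopyranose
Conditions: 2-methoxypropene, TsOH (cat.), DMF, 0 °C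
Reagents that add atoms: 2-methoxypropene, COC(C)=C
Why: Kinetic acetalisation with an enol ether: the primary O6 reacts first and closes onto O4, then the cis-2,3-diol is bridged, which traps the pyranose form and leaves only the anomeric hydroxyl free. No stereocentre is created.

Step 2
Reactants: 2 2,3:4,6-di-O-isopropylidene-α-D-mannopyranose; 3 formaldehyde
Product: 4 2-C-(hydroxymethyl)-2,3:4,6-di-O-isopropylidene-D-mannopyranose (lactol, anomeric mixture)
Conditions: 37% aq. HCHO, K2CO3, MeOH, 65 °C
Reagents that add atoms: formaldehyde (3), C=O
Why: Base-mediated crossed aldol (hydroxymethylation) of the ring-opened aldehyde. The C2 enolate held in the dioxolane takes up formaldehyde on the face anti to the C3 substituent, and only that isomer can reclose to a cis-fused pyranose, so C7 replaces H-2 with the manno arrangement of O2. Reclosure to the lactol shields the now non-enolisable aldehyde.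

Step 3
Reactants: 4 2-C-(hydroxymethyl)-2,3:4,6-di-O-isopropylidene-D-mannopyranose; 5 benzoyl chloride
Product: 6 1-O-benzoyl-2-C-(benzoyloxymethyl)-2,3:4,6-di-O-isopropylidene-α-D-mannopyranose
Conditions: BzCl, pyridine, DMAP (cat.), CH2Cl2, 0 °C → rt
Reagents that add atoms: benzoyl chloride (5), O=C(Cl)c1ccccc1
Why: DMAP-catalysed esterification of the only two free hydroxyls. The C7 benzoate is kept to the end; the anomeric benzoate locks the pyranose and later serves as the leaving group of the carbocyclisation.

Step 4
Reactants: 6 1-O-benzoyl-2-C-(benzoyloxymethyl)-2,3:4,6-di-O-isopropylidene-α-D-mannopyranose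
Product: 7 1-O-benzoyl-2-C-(benzoyloxymethyl)-2,3-O-isopropylidene-α-D-mannopyranose
Conditions: 70% aq. AcOH, 40 °C
Reagents that add atoms: none
Why: Chemoselective acetal hydrolysis: the 4,6-dioxane acetonide with its axial methyl group is cleaved much faster than the cis-fused 2,3-dioxolane, and esters, the glycosyl ester included, are inert to aqueous acetic acid.

Step 5
Reactants: 7 1-O-benzoyl-2-C-(benzoyloxymethyl)-2,3-O-isopropylidene-α-D-mannopyranose
Product: 8 1-O-benzoyl-2-C-(benzoyloxymethyl)-6-deoxy-6-iodo-2,3-O-isopropylidene-α-D-mannopyranose
Conditions: I2, PPh3, imidazole, toluene, 70 °C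
Reagents that add atoms: iodine, II
Why: Garegg–Samuelsson (Appel-type) iodination: the alkoxyphosphonium ion of the unhindered primary O6 is displaced by iodide (SN2) while the secondary O4–H stays free.

Step 6
Reactants: 8 1-O-benzoyl-2-C-(benzoyloxymethyl)-6-deoxy-6-iodo-2,3-O-isopropylidene-α-D-mannopyranose; 5 benzoyl chloride
Product: 9 1,4-di-O-benzoyl-2-C-(benzoyloxymethyl)-6-deoxy-6-iodo-2,3-O-isopropylidene-α-D-mannopyranose
Conditions: BzCl, pyridine, DMAP (cat.), CH2Cl2, rt
Reagents that add atoms: benzoyl chloride (5), O=C(Cl)c1ccccc1
Why: Standard esterification of the one remaining hydroxyl; it installs the ester that becomes the C5 benzoate of the target.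

Step 7
Reactants: 9 1,4-di-O-benzoyl-2-C-(benzoyloxymethyl)-6-deoxy-6-iodo-2,3-O-isopropylidene-α-D-mannopyranose
Product: 10 1,4-di-O-benzoyl-2-C-(benzoyloxymethyl)-6-deoxy-2,3-O-isopropylidene-α-D-lyxo-hex-5-enopyranose
Conditions: AgF, pyridine, rt, dark
Reagents that add atoms: none
Why: Silver-assisted dehydroiodination (E2) of a 6-deoxy-6-iodopyranose to the exocyclic enol ether, the classical entry to hex-5-enopyranoses. The conditions are mild enough to leave the three esters and the acetonide untouched.

Step 8
Reactants: 10 1,4-di-O-benzoyl-2-C-(benzoyloxymethyl)-6-deoxy-2,3-O-isopropylidene-α-D-lyxo-hex-5-enopyranose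
Product: 12 ketol (cyclohexanone with C4 ketone; C3 methylene; C2–OH trans to O1 and O6; C5 and C7 benzoates; C1/C6 acetonide), via mercurated keto-aldehyde 11 (not isolated)
Conditions: Hg(OCOCF3)2 (10 mol%), acetone–H2O (4:1), rt
Reagents that add atoms: water, O (supplies the ketone oxygen); Hg(OCOCF3)2, O=C(O[Hg]OC(=O)C(F)(F)F)C(F)(F)F (its HgOCOCF3 unit is carried only by 11)
Why: Hg(OCOCF3)2 adds with water across the electron-rich exocyclic enol ether of 10 (hydroxymercuration, mercury on the terminal carbon); the C5 hemiketal opens and the anomeric hemiacetal benzoate collapses with loss of benzoic acid to the α-mercurated ketone–aldehyde 11. The mercury enolate of 11 adds to the aldehyde (intramolecular aldol) to form the C2–C3 bond, and protonolysis of the Hg–O bond returns divalent mercury, so a catalytic amount suffices. The closest known reaction type is the Ferrier carbocyclization of 6-deoxyhex-5-enopyranosides and their 1-O-acyl analogues to β-hydroxycyclohexanones. The single ring is closed in a 6-(enolexo)-exo-trig mode. Only C2 is new: in the chair transition state O6, the C5 benzoate and C7 are equatorial and O1 is axial, and the aldehyde oxygen takes the axial site where mercury can bridge it to the enolate oxygen and where its dipole opposes the C1–O1 bond, so the hydroxyl should emerge trans to O1 and O6. Regiochemistry needs no control because the mercurated C3 is the only nucleophilic carbon and the aldehyde on the quaternary C1 cannot enolise or epimerise; the near-neutral medium at room temperature should spare the benzoates, the acetonide and the elimination-prone ketol. The C2 configuration obtained is the one that the inverting esterification of step 14 converts into that of the target.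

Step 9
Reactants: 12 ketol
Product: 13 C2 tert-butyldimethylsilyl ether of ketol 12
Conditions: TBSOTf, 2,6-lutidine, CH2Cl2, −78 → 0 °C
Reagents that add atoms: tert-butyldimethylsilyl trifluoromethanesulfonate, CC(C)(C)[Si](C)(C)OS(=O)(=O)C(F)(F)F
Why: Silyl triflate silylation of a hindered secondary alcohol with a weak, hindered base at low temperature, which avoids β-elimination of the ketol. The silyl ether keeps O2 distinct from the hydroxyl generated next.

Step 10
Reactants: 13 C2 silyl ether ketone
Product: 14 C4 alcohol (C4–OH on the face of O2, O5 and C7; C2 silyl ether; C5 and C7 benzoates; C1/C6 acetonide)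
Conditions: NaBH4, CeCl3·7H2O, MeOH, −40 °C
Reagents that add atoms: none
Why: Luche-type carbonyl reduction under nearly neutral conditions, which limits benzoyl migration and β-elimination. The axial C2 silyl ether shields the axial trajectory at C4, so hydride should enter equatorially and give the alcohol cis to the C5 benzoate; this centre is removed in step 12.

Step 11
Reactants: 14 C4 alcohol
Product: 16 C4 phenyl selenide (SePh on the face of O1 and O6; inverted at C4), via C4 triflate 15 (not isolated)
Conditions: Tf2O, pyridine, CH2Cl2, −20 °C; then crude triflate, PhSeSePh/NaBH4, EtOH–THF, 0 °C → rt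
Reagents that add atoms: diphenyl diselenide, c1ccc(cc1)[Se][Se]c1ccccc1; trifluoromethanesulfonic anhydride, O=S(=O)(OS(=O)(=O)C(F)(F)F)C(F)(F)F (its triflyl group is carried only by 15)
Why: SN2 displacement of a secondary triflate by the soft, weakly basic phenylselenolate with inversion at C4. The cis C5 benzoate cannot participate from the rear, and selenolate favours substitution over elimination.

Step 12
Reactants: 16 C4 phenyl selenide
Product: 18 cyclohex-3-ene (C2 silyl ether trans to O1; C5 and C7 benzoates; C1/C6 acetonide), via selenoxide 17 (not isolated)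
Conditions: 30% H2O2, pyridine, CH2Cl2, 0 °C → rt
Reagents that add atoms: hydrogen peroxide, OO (its oxygen is carried only by 17)
Why: Selenide oxidation followed by selenoxide syn elimination. Selenoxides eliminate away from an oxygen-bearing carbon (an allylic ester forms in preference to an enol ester), so the syn hydrogen at C3 is lost and the C3=C4 alkene results; pyridine buffers the selenenic acid.

Step 13
Reactants: 18 cyclohex-3-ene silyl ether
Product: 19 allylic alcohol (C2–OH trans to O1 and O6; C5 and C7 benzoates; C1/C6 acetonide)
Conditions: HF·pyridine, pyridine, THF, 0 °C → rt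
Reagents that add atoms: none
Why: Fluoride-mediated Si–O cleavage under buffered, non-basic conditions, which should cause no acyl migration and leave the acetonide intact.

Step 14
Reactants: 19 allylic alcohol; 20 benzoic acid
Product: 21 tribenzoate acetonide (C2–OBz cis to O1 and O6; C5 and C7 benzoates; C1/C6 acetonide)
Conditions: PhCO2H, PPh3, DIAD, toluene, 0 °C → rt
Reagents that add atoms: benzoic acid (20), O=C(O)c1ccccc1
Why: Mitsunobu esterification: the allylic C2 alkoxyphosphonium ion is displaced by benzoate with inversion (SN2), the nucleophile arriving on the face of the tied-back O1 and not on that of the C7 arm. This sets the C2 benzoate cis to O1 as in the target.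

Step 15
Reactants: 21 tribenzoate acetonide
Product: 22 target CNP0128482.1 (1-C-(benzoyloxymethyl)cyclohex-3-ene-1,2,5,6-tetrol 2,5-dibenzoate; O1, O2 and O6 cis; O5 trans)
Conditions: TFA–H2O (9:1), CH2Cl2, 0 °C
Reagents that add atoms: none
Why: Acid-catalysed acetal hydrolysis releases the cis C1/C6 diol. Benzoates survive aqueous acid, and migration to the tertiary O1 or to the trans-disposed O6 should be slow at this temperature.

## Compound list

1 | D-mannose | OC[C@H]1OC(O)[C@@H](O)[C@@H](O)[C@@H]1O | starting material
2 | 2,3:4,6-di-O-isopropylidene-α-D-mannopyranose | CC1(C)OC[C@H]2O[C@H](O)[C@H]3OC(C)(C)O[C@H]3[C@@H]2O1 | intermediate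
3 | formaldehyde | C=O | starting material
4 | 2-C-(hydroxymethyl)-2,3:4,6-di-O-isopropylidene-D-mannopyranose | CC1(C)OC[C@H]2OC(O)[C@@]3(CO)OC(C)(C)O[C@H]3[C@@H]2O1 | intermediate
5 | benzoyl chloride | O=C(Cl)c1ccccc1 | starting material
6 | 1-O-benzoyl-2-C-(benzoyloxymethyl)-2,3:4,6-di-O-isopropylidene-α-D-mannopyranose | CC1(C)OC[C@H]2O[C@H](OC(=O)c3ccccc3)[C@@]4(COC(=O)c3ccccc3)OC(C)(C)O[C@H]4[C@@H]2O1 | intermediate
7 | 1-O-benzoyl-2-C-(benzoyloxymethyl)-2,3-O-isopropylidene-α-D-mannopyranose | OC[C@H]1O[C@H](OC(=O)c2ccccc2)[C@@]3(COC(=O)c2ccccc2)OC(C)(C)O[C@H]3[C@@H]1O | intermediate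
8 | 1-O-benzoyl-2-C-(benzoyloxymethyl)-6-deoxy-6-iodo-2,3-O-isopropylidene-α-D-mannopyranose | IC[C@H]1O[C@H](OC(=O)c2ccccc2)[C@@]3(COC(=O)c2ccccc2)OC(C)(C)O[C@H]3[C@@H]1O | intermediate
9 | 1,4-di-O-benzoyl-2-C-(benzoyloxymethyl)-6-deoxy-6-iodo-2,3-O-isopropylidene-α-D-mannopyranose | IC[C@H]1O[C@H](OC(=O)c2ccccc2)[C@@]3(COC(=O)c2ccccc2)OC(C)(C)O[C@H]3[C@@H]1OC(=O)c1ccccc1 | intermediate
10 | 1,4-di-O-benzoyl-2-C-(benzoyloxymethyl)-6-deoxy-2,3-O-isopropylidene-α-D-lyxo-hex-5-enopyranose | C=C1O[C@H](OC(=O)c2ccccc2)[C@@]3(COC(=O)c2ccccc2)OC(C)(C)O[C@H]3[C@@H]1OC(=O)c1ccccc1 | intermediate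
11 | 4-O-benzoyl-2-C-(benzoyloxymethyl)-6-deoxy-2,3-O-isopropylidene-6-(trifluoroacetoxymercurio)-D-lyxo-hexos-5-ulose, open-chain aldehyde, not isolated | O=C[C@@]1(COC(=O)c2ccccc2)OC(C)(C)O[C@H]1[C@H](OC(=O)c1ccccc1)C(=O)C[Hg]OC(=O)C(F)(F)F | intermediate
12 | ketol: C4 ketone, C2–OH trans to O1 and O6, C5 and C7 benzoates, C1/C6 acetonide | O=C(OC[C@]12OC(C)(C)O[C@H]1[C@H](OC(=O)c1ccccc1)C(=O)C[C@@H]2O)c1ccccc1 | intermediate
13 | C2 tert-butyldimethylsilyl ether of 12 | O=C(OC[C@]12OC(C)(C)O[C@H]1[C@H](OC(=O)c1ccccc1)C(=O)C[C@@H]2O[Si](C)(C)C(C)(C)C)c1ccccc1 | intermediate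
14 | C4 alcohol, C4–OH cis to the C5 benzoate and the C2 silyl ether | O=C(OC[C@]12OC(C)(C)O[C@H]1[C@H](OC(=O)c1ccccc1)[C@H](O)C[C@@H]2O[Si](C)(C)C(C)(C)C)c1ccccc1 | intermediate
15 | C4 triflate of 14, not isolated | O=C(OC[C@]12OC(C)(C)O[C@H]1[C@H](OC(=O)c1ccccc1)[C@H](OS(=O)(=O)C(F)(F)F)C[C@@H]2O[Si](C)(C)C(C)(C)C)c1ccccc1 | intermediate
16 | C4 phenyl selenide, SePh trans to the C5 benzoate | O=C(OC[C@]12OC(C)(C)O[C@H]1[C@H](OC(=O)c1ccccc1)[C@@H]([Se]c1ccccc1)C[C@@H]2O[Si](C)(C)C(C)(C)C)c1ccccc1 | intermediate
17 | selenoxide of 16, not isolated | O=C(OC[C@]12OC(C)(C)O[C@H]1[C@H](OC(=O)c1ccccc1)[C@@H]([Se](=O)c1ccccc1)C[C@@H]2O[Si](C)(C)C(C)(C)C)c1ccccc1 | intermediate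
18 | cyclohex-3-ene, C2 silyl ether trans to O1, C5 and C7 benzoates, C1/C6 acetonide | O=C(OC[C@]12OC(C)(C)O[C@H]1[C@H](OC(=O)c1ccccc1)C=C[C@@H]2O[Si](C)(C)C(C)(C)C)c1ccccc1 | intermediate
19 | allylic alcohol, C2–OH trans to O1 | O=C(OC[C@]12OC(C)(C)O[C@H]1[C@H](OC(=O)c1ccccc1)C=C[C@@H]2O)c1ccccc1 | intermediate
20 | benzoic acid | O=C(O)c1ccccc1 | starting material
21 | tribenzoate acetonide, C2–OBz cis to O1 | O=C(OC[C@]12OC(C)(C)O[C@H]1[C@H](OC(=O)c1ccccc1)C=C[C@H]2OC(=O)c1ccccc1)c1ccccc1 | intermediate
22 | CNP0128482.1 | O=C(OC[C@@]1(O)[C@H](OC(=O)c2ccccc2)C=C[C@@H](OC(=O)c2ccccc2)[C@@H]1O)c1ccccc1 | target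

## Step count and weak points

Total: 15 steps. Longest linear sequence: 15 steps from 1 (the route is fully linear).

Step 8 (key step). The most likely failure is insufficient facial control in the aldol ring closure. The bridged chair argument predicts the C2 hydroxyl trans to O1, but an open transition state would place it cis, and the balance for an acetonide-fused, α-quaternary aldehyde is not secured by precedent. Slow hydroxymercuration of the acyloxy-flanked enol ether and dehydration of the ketol are secondary concerns. Fallback (sets out from 10, returns at 21): whatever portion closes the other way is used, not discarded. The C2-epimeric ketol F1 is taken through the operations of steps 9–13: its silyl ether F2, the C4 alcohol F3, the triflate F4, the phenyl selenide F5, the selenoxide F6 and the alkene F7 lead to the cis allylic alcohol F8. The alcohol F8 is acylated directly with 5 (pyridine, DMAP), that is with retention in place of the Mitsunobu inversion, to give 21.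

Step 14. Displacement at a carbinol carbon next to the quaternary C1 may be slow, which opens the way to SN2' attack at C4, to elimination toward a diene, or to partial retention through an acyloxyphosphonium pathway. Fallback (sets out from 19, returns at 21): oxidation of 19 with Dess–Martin periodinane to the enone F9, then Luche reduction (NaBH4, CeCl3·7H2O, MeOH, −78 °C), in which hydride should add anti to the pseudo-axial C1–O1 bond (Felkin–Anh), gives the cis allylic alcohol F8. The alcohol F8 is benzoylated with 5 to give 21.

Step 11. Substitution at a secondary carbon next to an oxygenated carbon and 1,3 to a bulky silyl ether may be sluggish, so decomposition of the triflate or E2 elimination (possibly toward C5) can intervene. Fallback (sets out from 14, returns at 18): the Burgess reagent (methyl N-(triethylammoniosulfonyl)carbamate, toluene, 70 °C) converts 14 into the sulfamate ester F10, which undergoes thermal syn elimination. In 14 only a C3 hydrogen is syn to O4, because H-5 is trans to it, so the alkene can form only toward C3 and 18 is reached without a substitution step.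

Step 2. Crossed Cannizzaro reduction of the non-enolisable product aldehyde by excess formaldehyde, or slow ring opening of the pyranose lactol, may limit conversion; hydroxymethylation is better established on furanose acetonides. Fallback (sets out from 1, returns at 12): thermodynamic acetonation of 1 (acetone, H2SO4) gives the furanose diacetonide F11, and hydroxymethylation with 3 and K2CO3 then gives the branched furanose F12. HCl in MeOH at reflux converts it into the methyl pyranoside F13, and equilibrating acetonation (acetone, 2,2-dimethoxypropane, TsOH, then brief aqueous acid) gives the 2,3-acetonide F14. Iodination with I2/PPh3/imidazole gives the 6-iodide F15, acylation with 5 in pyridine gives the dibenzoate F16, and AgF in pyridine gives the methyl hex-5-enopyranoside F17. The enol ether F17 enters the Hg(OCOCF3)2 carbocyclization through the same intermediate 11 and gives 12. This sequence is kept in reserve because the acetonation of the methyl pyranoside must choose the ring-fused O2/O3 acetal over a spiro O2/O7 acetal and the iodination must distinguish O6 from O7, two selectivities that the main route avoids.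

## Further compounds

F1 | step 8 | C2-epimeric ketol, C2–OH cis to O1 and O6 | O=C(OC[C@]12OC(C)(C)O[C@H]1[C@H](OC(=O)c1ccccc1)C(=O)C[C@H]2O)c1ccccc1
F2 | step 8 | C2 tert-butyldimethylsilyl ether of F1 | O=C(OC[C@]12OC(C)(C)O[C@H]1[C@H](OC(=O)c1ccccc1)C(=O)C[C@H]2O[Si](C)(C)C(C)(C)C)c1ccccc1
F3 | step 8 | C4 alcohol of the epimeric series, C4–OH trans to the C5 benzoate | O=C(OC[C@]12OC(C)(C)O[C@H]1[C@H](OC(=O)c1ccccc1)[C@@H](O)C[C@H]2O[Si](C)(C)C(C)(C)C)c1ccccc1
F4 | step 8 | C4 triflate of F3 | O=C(OC[C@]12OC(C)(C)O[C@H]1[C@H](OC(=O)c1ccccc1)[C@@H](OS(=O)(=O)C(F)(F)F)C[C@H]2O[Si](C)(C)C(C)(C)C)c1ccccc1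
F5 | step 8 | C4 phenyl selenide of the epimeric series, SePh cis to the C5 benzoate | O=C(OC[C@]12OC(C)(C)O[C@H]1[C@H](OC(=O)c1ccccc1)[C@H]([Se]c1ccccc1)C[C@H]2O[Si](C)(C)C(C)(C)C)c1ccccc1
F6 | step 8 | selenoxide of F5 | O=C(OC[C@]12OC(C)(C)O[C@H]1[C@H](OC(=O)c1ccccc1)[C@H]([Se](=O)c1ccccc1)C[C@H]2O[Si](C)(C)C(C)(C)C)c1ccccc1
F7 | step 8 | cyclohex-3-ene with C2 silyl ether cis to O1 | O=C(OC[C@]12OC(C)(C)O[C@H]1[C@H](OC(=O)c1ccccc1)C=C[C@H]2O[Si](C)(C)C(C)(C)C)c1ccccc1
F8 | step 8 | cis allylic alcohol, C2–OH cis to O1 | O=C(OC[C@]12OC(C)(C)O[C@H]1[C@H](OC(=O)c1ccccc1)C=C[C@H]2O)c1ccccc1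
F9 | step 14 | cyclohex-3-en-2-one with C5 and C7 benzoates and C1/C6 acetonide | O=C(OC[C@]12OC(C)(C)O[C@H]1[C@H](OC(=O)c1ccccc1)C=CC2=O)c1ccccc1
F10 | step 11 | C4 N-(methoxycarbonyl)sulfamate of 14, triethylammonium salt | O=C(OC[C@]12OC(C)(C)O[C@H]1[C@H](OC(=O)c1ccccc1)[C@H](OS(=O)(=O)[N-]C(=O)OC)C[C@@H]2O[Si](C)(C)C(C)(C)C)c1ccccc1.CC[NH+](CC)CC
F11 | step 2 | 2,3:5,6-di-O-isopropylidene-D-mannofuranose | CC1(C)OC[C@@H](O1)[C@H]2OC(O)[C@H]3OC(C)(C)O[C@@H]23
F12 | step 2 | 2-C-(hydroxymethyl)-2,3:5,6-di-O-isopropylidene-D-mannofuranose | CC1(C)OC[C@@H](O1)[C@H]2OC(O)[C@@]3(CO)OC(C)(C)O[C@@H]23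
F13 | step 2 | methyl 2-C-(hydroxymethyl)-α-D-mannopyranoside | OC[C@H]1O[C@H](OC)[C@](O)(CO)[C@@H](O)[C@@H]1O
F14 | step 2 | methyl 2-C-(hydroxymethyl)-2,3-O-isopropylidene-α-D-mannopyranoside | OC[C@H]1O[C@H](OC)[C@@]2(CO)OC(C)(C)O[C@H]2[C@@H]1O
F15 | step 2 | methyl 6-deoxy-2-C-(hydroxymethyl)-6-iodo-2,3-O-isopropylidene-α-D-mannopyranoside | IC[C@H]1O[C@H](OC)[C@@]2(CO)OC(C)(C)O[C@H]2[C@@H]1O
F16 | step 2 | methyl 4-O-benzoyl-2-C-(benzoyloxymethyl)-6-deoxy-6-iodo-2,3-O-isopropylidene-α-D-mannopyranoside | IC[C@H]1O[C@H](OC)[C@@]2(COC(=O)c3ccccc3)OC(C)(C)O[C@H]2[C@@H]1OC(=O)c1ccccc1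
F17 | step 2 | methyl 4-O-benzoyl-2-C-(benzoyloxymethyl)-6-deoxy-2,3-O-isopropylidene-α-D-lyxo-hex-5-enopyranoside | O=C(OC[C@]12OC(C)(C)O[C@H]1[C@H](OC(=O)c1ccccc1)C(=C)O[C@@H]2OC)c1ccccc1
A1 | alternative 1 | cis-1,6-diol cyclohexene with p-methoxybenzyl ethers at O2, O5 and O7 | COc1ccc(COC[C@@]2(O)[C@H](OCc3ccc(OC)cc3)C=C[C@@H](OCc3ccc(OC)cc3)[C@@H]2O)cc1
A2 | alternative 1 | (Z)-keto-aldehyde with C1 ketone, C6 aldehyde and p-methoxybenzyl ethers at O2, O5 and O7 | COc1ccc(COCC(=O)[C@H](OCc2ccc(OC)cc2)/C=C\[C@@H](OCc2ccc(OC)cc2)C=O)cc1
A3 | alternative 1 | samarium diiodide | I[Sm]I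
A4 | alternative 2 | cis-fused ethylidene acetal bridging O1 and O2, with C4 ketone and C5=C6 alkene | O=C(OC[C@@]12O[C@@H](C)O[C@@H]1CC(=O)C=C2)c1ccccc1
A5 | alternative 2 | 4-(benzoyloxymethyl)-4-hydroxycyclohexa-2,5-dien-1-one | O=C(OCC1(O)C=CC(=O)C=C1)c1ccccc1
A6 | alternative 2 | acetaldehyde | CC=O
A7 | alternative 3 | acyloin with quaternary C1 carbinol, C2 ketone and C5/C6 acetonide | COc1ccc(COC[C@@]2(O)C(=O)CC[C@H]3OC(C)(C)O[C@H]23)cc1
A8 | alternative 3 | saturated keto-aldehyde with C1 ketone, C2 aldehyde and C5/C6 acetonide | COc1ccc(COCC(=O)[C@H]2OC(C)(C)O[C@@H]2CCC=O)cc1
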